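Assumptions and conventions (remarks on the chemistry):
- Compound 1 (the commercial cis/trans epoxide of (R)-(+)-limonene) and compound 17 are taken as purchased; both epoxide isomers converge in step 1.
- Bicyclic compounds are named with eudesmane numbering: ring A = C1–C5 and C10, ring B = C5–C10, isopropenyl C11–C13 on C7, methyl C14 on C10, methyl C15 on C4. β is the face of C14.
- Arene carbons: Ar1 carries the CH2, Ar2 the oxygen that comes from the alkyne, Ar4 the oxygen of the ethoxy group, Ar6 the oxygen of the former ketene carbonyl; Ar3 and Ar5 are the two CH positions.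
- Minor geometric isomers (steps 4 and 8) and the carbinol epimers of 25 are not specified in the SMILES.

## Structural features

The target is a meroterpenoid: a eudesmane (trans-decalin, rings A and B) joined through a single methylene, C1–CH2–Ar1, to a hexasubstituted benzene ring, a phloroglucinol that carries a formyl group at Ar3 and an isobutyryl group at Ar5. Four of the five stereocentres are contiguous along ring A (C1, C10, C5, C4): C10 is quaternary with an axial β-methyl, C5 has α-H, C1 carries the equatorial β-CH2Ar group, and C4 is a tertiary carbinol with equatorial α-OH and axial β-methyl. The fifth, C7 in ring B, carries the equatorial β-isopropenyl group. The 1,1-disubstituted alkene and the tertiary alcohol are acid-labile (hydration, hydrohalogenation, ionisation and elimination), the triphenol is easily oxidised, and the aldehyde limits the use of strong nucleophiles and oxidants. The real difficulty is to attach a fully substituted, doubly acylated phloroglucinol to a hindered CH2 next to the quaternary centre without Friedel–Crafts or Fries conditions, and to place two different acyl groups on two ring positions that are equivalent in the parent triphenol. The key step uses the fact that Ar1 lies between two oxygenated carbons (Ar2, Ar6) with the third oxygen at Ar4: Ar1 and Ar2 are the two carbons of a silyl ynol ether, and Ar3–Ar6 are the four carbons of a 3-alkoxycyclobutenone. The ring synthesis also delivers the three oxygens in three different states (OH, OSi, OEt), which allows Ar5 and Ar3 to be addressed one after the other under phenoxide direction.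

## Logic of the disconnections

31 to 30: the Ar4–O–ethyl bond is cut. The oxygen para to Ar1 arrives as an ether from the cyclobutenone and is unmasked last, when two ortho carbonyl groups make the aryloxide a good leaving group for SN2 attack at the ethyl carbon. The gain is that all three phenols stay distinguishable until the end. The demand is a dealkylation free of Brønsted and Lewis acid.

30 to 28: the Ar3–CHO bond is cut. Ar3 is the only ring CH left and is ortho to the free Ar2 hydroxyl, so a magnesium-phenoxide-directed formylation needs no regiocontrol. The demand is that the free tertiary alcohol and the aryl ketone tolerate the basic medium.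

28 to 22 (through 27, 26, 25, 24): the Ar5–acyl bond is cut in two stages, first the C(=O)–CH(CH3)2 bond (Grignard addition, then oxidation), then the Ar5–CHO bond. The acyl group is thus traced to a formyl group placed ortho to the one free phenol of 22, which replaces the Lewis-acid acyl shift. The gain is 22, an arene with both CH positions free and its oxygens differentiated. The demand is an efficient addition of a secondary Grignard reagent to a di-ortho-substituted aldehyde and one fluoride step that removes both silyl groups.

22 to 16 + 17: the bonds Ar1–Ar6 and Ar2–Ar3 are cut; the ring is formed by a pericyclic cascade in which Ar5–Ar6, originally a bond of 17, is broken and made again. This removes the whole arene and leaves an alkyne on the terpene and a four-carbon building block. The demand is one regiochemical event, the orientation of the ketene–alkyne cycloaddition, under neutral thermal conditions.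

16 to 13 (through 15, 14): the ynol ether is traced to an ester; one carbon (from dibromomethane) is inserted between the CH2 and the carboxyl carbon, and the O–Si bond is cut. The demand is clean carbenoid rearrangement and O-silylation.

13 to 9 (through 12, 11, 10): the silyl ether is removed, the ester is traced to an enol ether (oxidation), the tertiary alcohol to the epoxide (C3–H bond), and the enol ether C=C bond to the aldehyde. The aldehyde carbon of 9 thereby becomes the benzylic CH2 of the target. The demand is hydride attack at C3, not C4, of the epoxide.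

9 to 8: the two C–O bonds of the epoxide are cut. The demand is α-face and ring-alkene selectivity in the presence of the isopropenyl group and the aldehyde.

8 to 7: C1–C2 and C5–C10 are cut (intramolecular Diels–Alder). Both carbocycles and three stereocentres fall away. The demand is endo and facial control from the single stereocentre C7.

7 to 1 (through 6, 5, 4, 3, 2): the three C=C bonds made by olefination are cut back to a keto aldehyde, and this to the ring of limonene oxide. The demand is chemoselective olefination of the aldehyde before the ketone and E geometry in the dienophile.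

## Other disconnections considered

Alternative 1: The cut is in the terpene at C6–C7 (eudesmane numbering), the 1,10-closure of the farnesyl chain. Germacrene A synthase, a Mg2+-dependent cyclase, would ionise farnesyl diphosphate A1, close the ten-membered ring and deprotonate to (R)-germacrene A A2, with the isopropenyl group and the C7 configuration in place. A2 would then be joined to the arene biomimetically: the o-quinone methide A3 of 3-formyl-5-isobutyrylphloroglucinol alkylates C1, the C10 cation closes across the ring onto C4=C5, and water is captured at C4.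
- In favour: extreme brevity, no protecting groups, and the CH2–C1 bond, the decalin and four stereocentres would arise in one cascade. On step economy and on the number of stereocentres set per step this plan is the better one.
- Against: A2 is thermally labile (Cope rearrangement to the elemene skeleton) and acid-labile, and it needs an enzyme and a diphosphate substrate, not bench reagents. The cascade offers no handle on which alkene reacts, on hetero-Diels–Alder chroman formation versus C-alkylation, or on the fate of the C4 cation (water capture on either face, or elimination). A3 also dimerises.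
- Comparison: the chosen plan is longer but each bond is made by a step whose regio- and stereochemistry can be argued in advance. Mechanistically a cation cascade under conformational control stands against a pericyclic sequence with fixed orientation.

Alternative 2: The cut is C1–C2 and C5–C10. Me2AlCl activates the (E)-enal of trienal A4 for cycloaddition onto the tethered diene and gives eudesma-3,11-diene-1β-carbaldehyde A5 with rings A and B and the stereocentres C1, C5 and C10. A4 and A5 are identical with compounds 7 and 8.
- In favour: this is the step with the highest stereochemical return in the whole problem (three stereocentres including the quaternary one, against none in the benzannulation), and on that point it is the better disconnection.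
- Against, as the central step: it says nothing about the arene. A plan built on it would attach a preformed phloroglucinol derivative to the aldehyde carbon of A5 (aryl-metal addition and benzylic deoxygenation, or reductive alkylation). That could be shorter by several steps than building the ring, and is named as an advantage. It needs, however, a deoxygenation without acid or hydrogenolysis next to the isopropenyl group, and an arene whose oxygens are not differentiated for the two acylations.
- Comparison: the two disconnections are complementary. The chosen plan keeps this cycloaddition as step 6 and adds the de novo arene synthesis, which gives regiochemical definition of the ring at the price of length.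

Alternative 3: The cut is one ring bond of the arene next to the acyl-bearing carbon. KOH in methanol would open pyrone A6 to the triketo ester A7, whose doubly activated methylene attacks the ester carbon (Claisen closure) to give the deformyl target A8 with the isobutyryl group already in place; formylation would finish the synthesis.
- In favour: the acyl group is built in (it saves the three steps 14–16), there is no O-alkyl or O-silyl group on the arene to remove (it avoids step 19), and the sequence from the terpene aldehyde could be markedly shorter. On step economy and protecting-group economy this plan is the better one.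
- Against: A6 needs C-alkylation of a 4-hydroxypyrone by a hindered terpenylmethyl unit and a side-chain acylation through a dianion. A7 can also close by aldol condensation to a resorcylate or re-lactonise, and the branch at its α-carbon slows the wanted Claisen mode.
- Comparison: both plans build the arene on the terpene CH2 and both end with a phenoxide-directed formylation (equal). The alternative relies on a thermodynamically steered ionic condensation with several possible closure modes, whereas the chosen plan relies on a pericyclic cascade with one possible orientation.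

Key step: step 13

## Route

Step 1
Reactants: 1 (4R)-limonene 1,2-oxide (cis/trans mixture)
Product: 3 (3R)-6-oxo-3-(prop-1-en-2-yl)heptanal, via limonene-1,2-diol 2 (not isolated)
Conditions: H5IO6, THF–H2O, 0 °C → rt
Reagents that add atoms: water, O
Why: Periodic acid hydrolyses the epoxide to the vicinal diol and cleaves it in the same flask (Malaprade glycol cleavage); both epoxide isomers converge, the stereocentre is not involved and the isopropenyl group is inert.

Step 2
Reactants: 3 (3R)-6-oxo-3-(prop-1-en-2-yl)heptanal
Product: 4 (2E,5R)-2-methyl-8-oxo-5-(prop-1-en-2-yl)non-2-enal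
Conditions: Ph3P=C(CH3)CHO, toluene, 90 °C
Reagents that add atoms: 2-(triphenylphosphoranylidene)propanal, CC(C=O)=P(c1ccccc1)(c1ccccc1)c1ccccc1
Why: Wittig olefination with a formyl-stabilised ylide, which reacts with the aldehyde but not with the methyl ketone and should give the E enal; the neutral medium avoids aldol cyclisation of the keto aldehyde.

Step 3
Reactants: 4 (2E,5R)-2-methyl-8-oxo-5-(prop-1-en-2-yl)non-2-enal
Product: 5 (5R,7E)-8-methyl-5-(prop-1-en-2-yl)deca-7,9-dien-2-one
Conditions: Ph3PCH3Br, KN(SiMe3)2 (1.05 equiv ylide), THF, −78 → 0 °C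
Reagents that add atoms: methyltriphenylphosphonium bromide, C[P+](c1ccccc1)(c1ccccc1)c1ccccc1.[Br-]
Why: Wittig methylenation; at low temperature the non-stabilised ylide should take the aldehyde well before the enolisable methyl ketone, and the 7E geometry of step 2 is untouched.

Step 4
Reactants: 5 (5R,7E)-8-methyl-5-(prop-1-en-2-yl)deca-7,9-dien-2-one
Product: 6 (2E,6R,8E)-N-methoxy-N,3,9-trimethyl-6-(prop-1-en-2-yl)undeca-2,8,10-trienamide
Conditions: (EtO)2P(O)CH2C(O)N(OMe)Me, NaH, THF, 0 → 50 °C; chromatographic removal of the 2Z isomer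
Reagents that add atoms: diethyl {2-[methoxy(methyl)amino]-2-oxoethyl}phosphonate, CCOP(=O)(OCC)CC(=O)N(C)OC
Why: Horner–Wadsworth–Emmons olefination of the methyl ketone; the E isomer (amide trans to the long chain) should predominate, and the minor Z isomer is removed here so that the dienophile geometry is uniform.

Step 5
Reactants: 6 (2E,6R,8E)-N-methoxy-N,3,9-trimethyl-6-(prop-1-en-2-yl)undeca-2,8,10-trienamide
Product: 7 (2E,6R,8E)-3,9-dimethyl-6-(prop-1-en-2-yl)undeca-2,8,10-trienal
Conditions: i-Bu2AlH, THF, −78 °C; aq. potassium sodium tartrate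
Reagents that add atoms: none
Why: Reduction of a Weinreb amide stops at the chelated aluminium hemiaminal, which releases the aldehyde only on work-up; neither over-reduction nor E/Z isomerisation is expected at −78 °C.

Step 6
Reactants: 7 (2E,6R,8E)-3,9-dimethyl-6-(prop-1-en-2-yl)undeca-2,8,10-trienal
Product: 8 eudesma-3,11-diene-1β-carbaldehyde
Conditions: Me2AlCl (1.2 equiv), CH2Cl2, −78 → −20 °C
Reagents that add atoms: none
Why: Lewis-acid-promoted intramolecular Diels–Alder reaction with a four-carbon tether, forming C1–C2 and C5–C10. The E dienophile places CHO and the C10 methyl cis, and the endo-CHO transition state puts the tether exo and gives the trans ring fusion (5α-H, 10β-CH3). The chair-like tether with equatorial isopropenyl at C7 fixes the face, so C1, C5 and C10 all follow from C7.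

Step 7
Reactants: 8 eudesma-3,11-diene-1β-carbaldehyde
Product: 9 3α,4α-epoxyeudesm-11-ene-1β-carbaldehyde
Conditions: mCPBA (1.05 equiv), NaHCO3, CH2Cl2, −20 → 0 °C
Reagents that add atoms: mCPBA (3-chloroperoxybenzoic acid), O=C(OO)c1cccc(Cl)c1
Why: Prilezhaev epoxidation; the trisubstituted ring alkene is more nucleophilic than the isopropenyl group (as in limonene) and is epoxidised faster than the aldehyde is oxidised. The peracid comes from the α face because the β face at C4 is screened by the axial C10 methyl, which sets C3 and C4.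

Step 8
Reactants: 9 3α,4α-epoxyeudesm-11-ene-1β-carbaldehyde
Product: 10 3α,4α-epoxy-1β-(2-methoxyethenyl)eudesm-11-ene (E/Z mixture)
Conditions: MeOCH2PPh3Cl, KN(SiMe3)2, THF, −78 °C → rt
Reagents that add atoms: (methoxymethyl)triphenylphosphonium chloride, COC[P+](c1ccccc1)(c1ccccc1)c1ccccc1.[Cl-]
Why: Wittig reaction with (methoxymethylidene)triphenylphosphorane homologates the hindered aldehyde to the enol ether; the epoxide is inert to the ylide, and C1 keeps the more stable equatorial β configuration even if it enolises.

Step 9
Reactants: 10 3α,4α-epoxy-1β-(2-methoxyethenyl)eudesm-11-ene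
Product: 11 1β-(2-methoxyethenyl)eudesm-11-en-4α-ol
Conditions: LiEt3BH, THF, 0 → 65 °C
Reagents that add atoms: none
Why: SN2 opening of the trisubstituted epoxide by the strongly nucleophilic borohydride at the secondary carbon C3 leaves the C4–O bond intact, so the 4α-hydroxy, 4β-methyl configuration is that of the epoxide; the enol ether and the alkene are inert to hydride.

Step 10
Reactants: 11 1β-(2-methoxyethenyl)eudesm-11-en-4α-ol
Product: 12 methyl (4α-hydroxyeudesm-11-en-1β-yl)acetate
Conditions: pyridinium chlorochromate [C5H5NH][CrO3Cl], NaOAc, CH2Cl2, rt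
Reagents that add atoms: pyridinium chlorochromate, [O-][Cr](=O)(=O)Cl.c1cc[nH+]cc1
Why: Oxidation of an enol ether to the ester by hexavalent chromium completes the one-carbon homologation of aldehyde 9 to the ester in two steps; the tertiary alcohol cannot be oxidised and the acetate buffer protects the isopropenyl group.

Step 11
Reactants: 12 methyl (4α-hydroxyeudesm-11-en-1β-yl)acetate
Product: 13 methyl [4α-(triethylsilyloxy)eudesm-11-en-1β-yl]acetate
Conditions: Et3SiOTf, 2,6-lutidine, CH2Cl2, −78 → 0 °C
Reagents that add atoms: triethylsilyl trifluoromethanesulfonate, CC[Si](CC)(CC)OS(=O)(=O)C(F)(F)F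
Why: Silylation of a hindered tertiary alcohol with the silyl triflate; the ether shields the hydroxyl from the lithium bases of step 12 and from ketene capture in step 13.

Step 12
Reactants: 13 methyl [4α-(triethylsilyloxy)eudesm-11-en-1β-yl]acetate
Product: 16 triisopropyl({3-[4α-(triethylsilyloxy)eudesm-11-en-1β-yl]prop-1-yn-1-yl}oxy)silane, via lithium dibromoenolate 14 (not isolated), via lithium ynolate 15 (not isolated)
Conditions: CH2Br2, lithium 2,2,6,6-tetramethylpiperidide, THF, −78 °C; n-BuLi, −78 °C → rt; i-Pr3SiOTf, −78 → 0 °C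
Reagents that add atoms: dibromomethane, BrCBr; triisopropylsilyl trifluoromethanesulfonate, CC(C)[Si](C(C)C)(C(C)C)OS(=O)(=O)C(F)(F)F
Why: Kowalski ester homologation stopped at the ynolate: LiCHBr2 adds to the ester, loss of methoxide gives enolate 14, and bromine–lithium exchange gives a carbenoid whose 1,2-shift gives ynolate 15. The bulky silyl triflate then silylates oxygen, not carbon, and no stereocentre is touched.

Step 13
Reactants: 16 triisopropyl({3-[4α-(triethylsilyloxy)eudesm-11-en-1β-yl]prop-1-yn-1-yl}oxy)silane; 17 3-ethoxycyclobut-2-en-1-one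
Product: 22 5-ethoxy-2-{[4α-(triethylsilyloxy)eudesm-11-en-1β-yl]methyl}-3-(triisopropylsilyloxy)phenol, via ethoxyvinylketene 18 (not isolated), via vinylcyclobutenone 19 (not isolated), via dienylketene 20 (not isolated), via cyclohexadienone 21 (not isolated)
Conditions: 17 (1.5 equiv), toluene (0.5 M), sealed tube, argon, 80 °C then 110 °C
Reagents that add atoms: none
Why: Heating opens 17 by 4π-electrocyclic cleavage of its C1–C4 bond to ethoxyvinylketene 18. The ketene C=C bond of 18 adds [2+2] to the alkyne of 16: the alkyne carbon β to oxygen, which carries the terpenyl CH2, is the nucleophilic terminus and bonds to the electrophilic ketene carbonyl carbon (Ar1–Ar6), while the siloxy carbon bonds to the ketene α-carbon (Ar2–Ar3), giving 19. A second 4π opening of 19 gives dienylketene 20, whose thermal disrotatory 6π-electrocyclisation rejoins the two carbons that were C1 and C4 of 17 (Ar6–Ar5) and closes the six-membered carbocycle as 21, which tautomerises to phenol 22. The closest known reaction type is the Danheiser benzannulation of cyclobutenones with heteroatom-substituted alkynes, in its siloxyalkyne version that leads to resorcinol monosilyl ethers; the 3-alkoxy group on the cyclobutenone is an uncommon extension that supplies the third oxygen. No stereocentre is created, since the sp3 carbons of 19 and 21 vanish on aromatisation and the five terpene stereocentres are remote from the reacting π-system. The one selectivity needed is the orientation of the [2+2] step, and the polarisation of the silyl ynol ether against the ketene secures it, placing Ar1 between Ar2–OSi and Ar6–OH and the ethoxy group at Ar4. The neutral, reagent-free medium spares the isopropenyl group, and the triethylsilyl ether keeps the tertiary hydroxyl from adding to 18.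

Step 14
Reactants: 22 5-ethoxy-2-{[4α-(triethylsilyloxy)eudesm-11-en-1β-yl]methyl}-3-(triisopropylsilyloxy)phenol
Product: 24 6-ethoxy-2-hydroxy-3-{[4α-(triethylsilyloxy)eudesm-11-en-1β-yl]methyl}-4-(triisopropylsilyloxy)benzaldehyde, via hydroxymethylphenol 23 (not isolated)
Conditions: MgCl2, Et3N, (CH2O)n, MeCN, 80 °C
Reagents that add atoms: paraformaldehyde (as formaldehyde), C=O
Why: Magnesium-phenoxide-mediated ortho-formylation (Casnati–Skattebøl): the phenoxide of the only free hydroxyl (Ar6) delivers formaldehyde to its one free ortho carbon, Ar5, and a second formaldehyde oxidises the benzylic alkoxide by hydride transfer. No acid is involved, so both silyl ethers and the isopropenyl group should survive.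

Step 15
Reactants: 24 6-ethoxy-2-hydroxy-3-{[4α-(triethylsilyloxy)eudesm-11-en-1β-yl]methyl}-4-(triisopropylsilyloxy)benzaldehyde
Product: 25 5-ethoxy-6-(1-hydroxy-2-methylpropyl)-2-{[4α-(triethylsilyloxy)eudesm-11-en-1β-yl]methyl}-3-(triisopropylsilyloxy)phenol (carbinol epimers)
Conditions: i-PrMgCl (3.5 equiv), LaCl3·2LiCl, THF, −20 → 0 °C
Reagents that add atoms: isopropylmagnesium chloride, CC(C)[Mg]Cl
Why: Grignard addition to the aldehyde after deprotonation of the phenol; the lanthanum salt raises carbonyl electrophilicity and suppresses β-hydride reduction, and the new carbinol centre is erased in step 16.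

Step 16
Reactants: 25 5-ethoxy-6-(1-hydroxy-2-methylpropyl)-2-{[4α-(triethylsilyloxy)eudesm-11-en-1β-yl]methyl}-3-(triisopropylsilyloxy)phenol
Product: 26 1-(6-ethoxy-2-hydroxy-3-{[4α-(triethylsilyloxy)eudesm-11-en-1β-yl]methyl}-4-(triisopropylsilyloxy)phenyl)-2-methylpropan-1-one
Conditions: MnO2 (activated, excess), CH2Cl2, rt
Reagents that add atoms: none
Why: MnO2 oxidises the benzylic alcohol selectively to the aryl ketone, which is stabilised by the hydrogen bond to the Ar6 hydroxyl; the alkene and the silyl ethers are inert.

Step 17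
Reactants: 26 1-(6-ethoxy-2-hydroxy-3-{[4α-(triethylsilyloxy)eudesm-11-en-1β-yl]methyl}-4-(triisopropylsilyloxy)phenyl)-2-methylpropan-1-one
Product: 28 1-(6-ethoxy-2,4-dihydroxy-3-{[4α-hydroxyeudesm-11-en-1β-yl]methyl}phenyl)-2-methylpropan-1-one, via monosilyl ether 27 (not isolated)
Conditions: Bu4NF (5 equiv), THF, argon, 0 → 45 °C
Reagents that add atoms: none
Why: Fluoride cleaves the aryl silyl ether at once and, on warming, the tertiary triethylsilyl ether as well, driven by the Si–F bond; the hydroxy ketone is stable to the basic medium.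

Step 18
Reactants: 28 1-(6-ethoxy-2,4-dihydroxy-3-{[4α-hydroxyeudesm-11-en-1β-yl]methyl}phenyl)-2-methylpropan-1-one
Product: 30 2-ethoxy-4,6-dihydroxy-5-{[4α-hydroxyeudesm-11-en-1β-yl]methyl}-3-(2-methylpropanoyl)benzaldehyde, via hydroxymethyl ketone 29 (not isolated)
Conditions: MgCl2, Et3N, (CH2O)n, THF, 65 °C
Reagents that add atoms: paraformaldehyde (as formaldehyde), C=O
Why: Second magnesium-mediated ortho-formylation, now directed by the Ar2 hydroxyl to Ar3, the only ring CH left; the Ar6 hydroxyl is tied up in the chelate with the ketone and the tertiary alcohol is inert.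

Step 19
Reactants: 30 2-ethoxy-4,6-dihydroxy-5-{[4α-hydroxyeudesm-11-en-1β-yl]methyl}-3-(2-methylpropanoyl)benzaldehyde
Product: 31 2,4,6-trihydroxy-3-{[4α-hydroxyeudesm-11-en-1β-yl]methyl}-5-(2-methylpropanoyl)benzaldehyde
Conditions: NaSEt, DMF, argon, 100 °C; then cold dilute HCl to pH 4
Reagents that add atoms: none
Why: SN2 dealkylation of the aryl ethyl ether by thiolate; the aryloxide leaving group is stabilised by two ortho carbonyl groups (a doubly vinylogous ester), and the non-acidic medium spares the isopropenyl group and the tertiary alcohol.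

## Compound list

1 | (4R)-limonene 1,2-oxide, cis/trans mixture | CC12OC1C[C@@H](CC2)C(C)=C | starting material
2 | (4R)-limonene-1,2-diol | CC1(O)C(O)C[C@@H](CC1)C(C)=C | intermediate (not isolated)
3 | (3R)-6-oxo-3-(prop-1-en-2-yl)heptanal | CC(=O)CC[C@H](CC=O)C(C)=C | intermediate
4 | (2E,5R)-2-methyl-8-oxo-5-(prop-1-en-2-yl)non-2-enal | CC(=O)CC[C@H](C/C=C(\C)C=O)C(C)=C | intermediate
5 | (5R,7E)-8-methyl-5-(prop-1-en-2-yl)deca-7,9-dien-2-one | CC(=O)CC[C@H](C/C=C(\C)C=C)C(C)=C | intermediate
6 | (2E,6R,8E)-N-methoxy-N,3,9-trimethyl-6-(prop-1-en-2-yl)undeca-2,8,10-trienamide | CON(C)C(=O)/C=C(\C)CC[C@H](C/C=C(\C)C=C)C(C)=C | intermediate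
7 | (2E,6R,8E)-3,9-dimethyl-6-(prop-1-en-2-yl)undeca-2,8,10-trienal | O=C/C=C(\C)CC[C@H](C/C=C(\C)C=C)C(C)=C | intermediate
8 | eudesma-3,11-diene-1β-carbaldehyde | C=C(C)[C@@H]1CC[C@@]2(C)[C@H](C=O)CC=C(C)[C@@H]2C1 | intermediate
9 | 3α,4α-epoxyeudesm-11-ene-1β-carbaldehyde | C=C(C)[C@@H]1CC[C@@]2(C)[C@H](C=O)C[C@H]3O[C@@]3(C)[C@@H]2C1 | intermediate
10 | 3α,4α-epoxy-1β-(2-methoxyethenyl)eudesm-11-ene (E/Z) | C=C(C)[C@@H]1CC[C@@]2(C)[C@H](C=COC)C[C@H]3O[C@@]3(C)[C@@H]2C1 | intermediate
11 | 1β-(2-methoxyethenyl)eudesm-11-en-4α-ol | C=C(C)[C@@H]1CC[C@@]2(C)[C@H](C=COC)CC[C@@](C)(O)[C@@H]2C1 | intermediate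
12 | methyl (4α-hydroxyeudesm-11-en-1β-yl)acetate | C=C(C)[C@@H]1CC[C@@]2(C)[C@H](CC(=O)OC)CC[C@@](C)(O)[C@@H]2C1 | intermediate
13 | methyl [4α-(triethylsilyloxy)eudesm-11-en-1β-yl]acetate | C=C(C)[C@@H]1CC[C@@]2(C)[C@H](CC(=O)OC)CC[C@@](C)(O[Si](CC)(CC)CC)[C@@H]2C1 | intermediate
14 | lithium 1,1-dibromo-3-[4α-(triethylsilyloxy)eudesm-11-en-1β-yl]prop-1-en-2-olate | C=C(C)[C@@H]1CC[C@@]2(C)[C@H](CC(O[Li])=C(Br)Br)CC[C@@](C)(O[Si](CC)(CC)CC)[C@@H]2C1 | intermediate (not isolated)
15 | lithium 3-[4α-(triethylsilyloxy)eudesm-11-en-1β-yl]prop-1-yn-1-olate | C=C(C)[C@@H]1CC[C@@]2(C)[C@H](CC#CO[Li])CC[C@@](C)(O[Si](CC)(CC)CC)[C@@H]2C1 | intermediate (not isolated)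
16 | triisopropyl({3-[4α-(triethylsilyloxy)eudesm-11-en-1β-yl]prop-1-yn-1-yl}oxy)silane | C=C(C)[C@@H]1CC[C@@]2(C)[C@H](CC#CO[Si](C(C)C)(C(C)C)C(C)C)CC[C@@](C)(O[Si](CC)(CC)CC)[C@@H]2C1 | intermediate
17 | 3-ethoxycyclobut-2-en-1-one | CCOC1=CC(=O)C1 | starting material
18 | 3-ethoxybuta-1,3-dien-1-one (ethoxyvinylketene) | C=C(OCC)C=C=O | intermediate (not isolated)
19 | 4-(1-ethoxyethenyl)-2-{[4α-(triethylsilyloxy)eudesm-11-en-1β-yl]methyl}-3-(triisopropylsilyloxy)cyclobut-2-en-1-one | C=C(C)[C@@H]1CC[C@@]2(C)[C@H](CC3=C(O[Si](C(C)C)(C(C)C)C(C)C)C(C(=C)OCC)C3=O)CC[C@@](C)(O[Si](CC)(CC)CC)[C@@H]2C1 | intermediate (not isolated)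
20 | 5-ethoxy-2-{[4α-(triethylsilyloxy)eudesm-11-en-1β-yl]methyl}-3-(triisopropylsilyloxy)hexa-1,3,5-trien-1-one | C=C(C)[C@@H]1CC[C@@]2(C)[C@H](CC(=C=O)C(O[Si](C(C)C)(C(C)C)C(C)C)=CC(=C)OCC)CC[C@@](C)(O[Si](CC)(CC)CC)[C@@H]2C1 | intermediate (not isolated)
21 | 5-ethoxy-2-{[4α-(triethylsilyloxy)eudesm-11-en-1β-yl]methyl}-3-(triisopropylsilyloxy)cyclohexa-2,4-dien-1-one | C=C(C)[C@@H]1CC[C@@]2(C)[C@H](CC3=C(O[Si](C(C)C)(C(C)C)C(C)C)C=C(OCC)CC3=O)CC[C@@](C)(O[Si](CC)(CC)CC)[C@@H]2C1 | intermediate (not isolated)
22 | 5-ethoxy-2-{[4α-(triethylsilyloxy)eudesm-11-en-1β-yl]methyl}-3-(triisopropylsilyloxy)phenol | C=C(C)[C@@H]1CC[C@@]2(C)[C@H](Cc3c(O)cc(OCC)cc3O[Si](C(C)C)(C(C)C)C(C)C)CC[C@@](C)(O[Si](CC)(CC)CC)[C@@H]2C1 | intermediate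
23 | 5-ethoxy-6-(hydroxymethyl)-2-{[4α-(triethylsilyloxy)eudesm-11-en-1β-yl]methyl}-3-(triisopropylsilyloxy)phenol | C=C(C)[C@@H]1CC[C@@]2(C)[C@H](Cc3c(O)c(CO)c(OCC)cc3O[Si](C(C)C)(C(C)C)C(C)C)CC[C@@](C)(O[Si](CC)(CC)CC)[C@@H]2C1 | intermediate (not isolated)
24 | 6-ethoxy-2-hydroxy-3-{[4α-(triethylsilyloxy)eudesm-11-en-1β-yl]methyl}-4-(triisopropylsilyloxy)benzaldehyde | C=C(C)[C@@H]1CC[C@@]2(C)[C@H](Cc3c(O)c(C=O)c(OCC)cc3O[Si](C(C)C)(C(C)C)C(C)C)CC[C@@](C)(O[Si](CC)(CC)CC)[C@@H]2C1 | intermediate
25 | 5-ethoxy-6-(1-hydroxy-2-methylpropyl)-2-{[4α-(triethylsilyloxy)eudesm-11-en-1β-yl]methyl}-3-(triisopropylsilyloxy)phenol | C=C(C)[C@@H]1CC[C@@]2(C)[C@H](Cc3c(O)c(C(O)C(C)C)c(OCC)cc3O[Si](C(C)C)(C(C)C)C(C)C)CC[C@@](C)(O[Si](CC)(CC)CC)[C@@H]2C1 | intermediate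
26 | 1-(6-ethoxy-2-hydroxy-3-{[4α-(triethylsilyloxy)eudesm-11-en-1β-yl]methyl}-4-(triisopropylsilyloxy)phenyl)-2-methylpropan-1-one | C=C(C)[C@@H]1CC[C@@]2(C)[C@H](Cc3c(O)c(C(=O)C(C)C)c(OCC)cc3O[Si](C(C)C)(C(C)C)C(C)C)CC[C@@](C)(O[Si](CC)(CC)CC)[C@@H]2C1 | intermediate
27 | 1-(6-ethoxy-2,4-dihydroxy-3-{[4α-(triethylsilyloxy)eudesm-11-en-1β-yl]methyl}phenyl)-2-methylpropan-1-one | C=C(C)[C@@H]1CC[C@@]2(C)[C@H](Cc3c(O)c(C(=O)C(C)C)c(OCC)cc3O)CC[C@@](C)(O[Si](CC)(CC)CC)[C@@H]2C1 | intermediate (not isolated)
28 | 1-(6-ethoxy-2,4-dihydroxy-3-{[4α-hydroxyeudesm-11-en-1β-yl]methyl}phenyl)-2-methylpropan-1-one | C=C(C)[C@@H]1CC[C@@]2(C)[C@H](Cc3c(O)c(C(=O)C(C)C)c(OCC)cc3O)CC[C@@](C)(O)[C@@H]2C1 | intermediate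
29 | 1-(2-ethoxy-4,6-dihydroxy-3-(hydroxymethyl)-5-{[4α-hydroxyeudesm-11-en-1β-yl]methyl}phenyl)-2-methylpropan-1-one | C=C(C)[C@@H]1CC[C@@]2(C)[C@H](Cc3c(O)c(C(=O)C(C)C)c(OCC)c(CO)c3O)CC[C@@](C)(O)[C@@H]2C1 | intermediate (not isolated)
30 | 2-ethoxy-4,6-dihydroxy-5-{[4α-hydroxyeudesm-11-en-1β-yl]methyl}-3-(2-methylpropanoyl)benzaldehyde | C=C(C)[C@@H]1CC[C@@]2(C)[C@H](Cc3c(O)c(C(=O)C(C)C)c(OCC)c(C=O)c3O)CC[C@@](C)(O)[C@@H]2C1 | intermediate
31 | 2,4,6-trihydroxy-3-{[4α-hydroxyeudesm-11-en-1β-yl]methyl}-5-(2-methylpropanoyl)benzaldehyde (CNP0498016.1) | C=C(C)[C@@H]1CC[C@@]2(C)[C@H](Cc3c(O)c(C=O)c(O)c(C(=O)C(C)C)c3O)CC[C@@](C)(O)[C@@H]2C1 | target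

## Step count and least certain steps

Total step count: 19. Longest linear sequence: 19 steps (1 to 31); 17 is purchased and enters at step 13.

Step 13 (key step). The electrocyclic opening of the push–pull-stabilised cyclobutenone may need a temperature at which the silyl ynol ether slowly decays; the sequence may stall at 19; and the phenolic product may be acylated by ketene 18. Fallback, from 16 back to 22: the vinylketene is generated without heat. Commercial ethyl (E)-3-ethoxybut-2-enoate is saponified to (E)-3-ethoxybut-2-enoic acid F1 and converted with oxalyl chloride into (E)-3-ethoxybut-2-enoyl chloride F2. Slow addition of F2 to 16 and Et3N in CH2Cl2 at 0 °C forms 18 by 1,4-dehydrochlorination, so that the [2+2] step to 19 runs cold, and only the final ring opening and 6π closure to 22 need brief heating in toluene.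

Step 19. SN2 attack at an ethyl (not a methyl) carbon of a substrate that is a dianion under the conditions may be slow, so that long heating erodes the formyl group (thiolate addition, deformylation) or oxidises the phenolate. Fallback, from 28 back to 31: the order of the last two operations is reversed, so that the harsh step precedes the aldehyde. Compound 28 is de-ethylated with NaSEt in DMF at 120 °C to 2-methyl-1-(2,4,6-trihydroxy-3-{[4α-hydroxyeudesm-11-en-1β-yl]methyl}phenyl)propan-1-one F3. F3 is then formylated at its single ring CH with MgCl2, Et3N and paraformaldehyde, through the hydroxymethyl triphenol F4, to give 31.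

Step 15. Hydride transfer from the secondary Grignard reagent may reduce the di-ortho-substituted, chelated aldehyde in place of addition, and the o-hydroxybenzyl alcohol may lose water to a quinone methide on isolation or during step 16. Fallback, from 22 back to 26, avoiding both aldehyde and carbinol: ortho-bromination of 22 (N-bromosuccinimide, catalytic i-Pr2NH, CH2Cl2, −78 °C) gives 6-bromo-5-ethoxy-2-{[4α-(triethylsilyloxy)eudesm-11-en-1β-yl]methyl}-3-(triisopropylsilyloxy)phenol F5. n-BuLi (2.2 equiv, THF, −78 °C) gives the lithium 6-lithiophenolate F6, which is acylated with N-methoxy-N-methylisobutyramide to give 26 directly. Should bromine enter para to the hydroxyl, the same operations followed by step 17 still converge on 28, because desilylation makes the two positions equivalent.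

Step 9. Attack at C3 from the β face is a diequatorial, not a trans-diaxial, opening in the rigid trans-decalin; it may be slow, and attack at the tertiary C4 or rearrangement of the epoxide may compete. Fallback, from 10 back to 11: reductive lithiation with lithium 4,4'-di-tert-butylbiphenylide in THF at −78 °C, then methanol. Electron transfer cleaves the C–O bond at the less substituted carbon without any backside attack and leaves the tertiary alkoxide, and alkenes and the enol ether are not reduced at this temperature. This fallback makes no compound outside the list (F0).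

Step 12. The carbenoid rearrangement may be incomplete with the branched substrate, the ynolate may be protonated (return to a homologous ester), and silylation may occur on carbon. Fallback, from 13 back to 16, making the ynolate by oxidation of an acetylide in place of ester homologation: i-Bu2AlH at −78 °C reduces 13 to [4α-(triethylsilyloxy)eudesm-11-en-1β-yl]acetaldehyde F7. Dimethyl (1-diazo-2-oxopropyl)phosphonate with K2CO3 in methanol gives 1β-(prop-2-yn-1-yl)-4α-(triethylsilyloxy)eudesm-11-ene F8. n-BuLi gives the lithium acetylide F9, LiOOt-Bu (from t-BuOOH and LiN(SiMe3)2) oxidises it to ynolate 15, and i-Pr3SiOTf gives 16.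

## Further compounds

F1 | step 13 | (E)-3-ethoxybut-2-enoic acid | CCO/C(C)=C/C(=O)O
F2 | step 13 | (E)-3-ethoxybut-2-enoyl chloride | CCO/C(C)=C/C(=O)Cl
F3 | step 19 | 2-methyl-1-(2,4,6-trihydroxy-3-{[4α-hydroxyeudesm-11-en-1β-yl]methyl}phenyl)propan-1-one | C=C(C)[C@@H]1CC[C@@]2(C)[C@H](Cc3c(O)cc(O)c(C(=O)C(C)C)c3O)CC[C@@](C)(O)[C@@H]2C1
F4 | step 19 | 2-methyl-1-(2,4,6-trihydroxy-3-(hydroxymethyl)-5-{[4α-hydroxyeudesm-11-en-1β-yl]methyl}phenyl)propan-1-one | C=C(C)[C@@H]1CC[C@@]2(C)[C@H](Cc3c(O)c(CO)c(O)c(C(=O)C(C)C)c3O)CC[C@@](C)(O)[C@@H]2C1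
F5 | step 15 | 6-bromo-5-ethoxy-2-{[4α-(triethylsilyloxy)eudesm-11-en-1β-yl]methyl}-3-(triisopropylsilyloxy)phenol | C=C(C)[C@@H]1CC[C@@]2(C)[C@H](Cc3c(O)c(Br)c(OCC)cc3O[Si](C(C)C)(C(C)C)C(C)C)CC[C@@](C)(O[Si](CC)(CC)CC)[C@@H]2C1
F6 | step 15 | lithium 5-ethoxy-6-lithio-2-{[4α-(triethylsilyloxy)eudesm-11-en-1β-yl]methyl}-3-(triisopropylsilyloxy)phenolate | C=C(C)[C@@H]1CC[C@@]2(C)[C@H](Cc3c(O[Li])c([Li])c(OCC)cc3O[Si](C(C)C)(C(C)C)C(C)C)CC[C@@](C)(O[Si](CC)(CC)CC)[C@@H]2C1
F0 | step 9 | none | none
F7 | step 12 | [4α-(triethylsilyloxy)eudesm-11-en-1β-yl]acetaldehyde | C=C(C)[C@@H]1CC[C@@]2(C)[C@H](CC=O)CC[C@@](C)(O[Si](CC)(CC)CC)[C@@H]2C1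
F8 | step 12 | 1β-(prop-2-yn-1-yl)-4α-(triethylsilyloxy)eudesm-11-ene | C=C(C)[C@@H]1CC[C@@]2(C)[C@H](CC#C)CC[C@@](C)(O[Si](CC)(CC)CC)[C@@H]2C1
F9 | step 12 | lithium acetylide of F8 | C=C(C)[C@@H]1CC[C@@]2(C)[C@H](CC#C[Li])CC[C@@](C)(O[Si](CC)(CC)CC)[C@@H]2C1
A1 | alternative 1 | (2E,6E)-farnesyl diphosphate | CC(C)=CCC/C(C)=C/CC/C(C)=C/COP(=O)(O)OP(=O)(O)O
A2 | alternative 1 | (R)-germacrene A | C=C(C)[C@@H]1CC/C(C)=C/CC/C(C)=C/C1
A3 | alternative 1 | 2,4-dihydroxy-5-methylidene-3-(2-methylpropanoyl)-6-oxocyclohexa-1,3-diene-1-carbaldehyde (o-quinone methide) | C=C1C(=O)C(C=O)=C(O)C(C(=O)C(C)C)=C1O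
A4 | alternative 2 | (2E,6R,8E)-3,9-dimethyl-6-(prop-1-en-2-yl)undeca-2,8,10-trienal | O=C/C=C(\C)CC[C@H](C/C=C(\C)C=C)C(C)=C
A5 | alternative 2 | eudesma-3,11-diene-1β-carbaldehyde | C=C(C)[C@@H]1CC[C@@]2(C)[C@H](C=O)CC=C(C)[C@@H]2C1
A6 | alternative 3 | 4-hydroxy-3-{[4α-hydroxyeudesm-11-en-1β-yl]methyl}-6-(3-methyl-2-oxobutyl)-2H-pyran-2-one | C=C(C)[C@@H]1CC[C@@]2(C)[C@H](CC3=C(O)C=C(CC(=O)C(C)C)OC3=O)CC[C@@](C)(O)[C@@H]2C1
A7 | alternative 3 | methyl 2-{[4α-hydroxyeudesm-11-en-1β-yl]methyl}-8-methyl-3,5,7-trioxononanoate | C=C(C)[C@@H]1CC[C@@]2(C)[C@H](CC(C(=O)OC)C(=O)CC(=O)CC(=O)C(C)C)CC[C@@](C)(O)[C@@H]2C1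
A8 | alternative 3 | 2-methyl-1-(2,4,6-trihydroxy-3-{[4α-hydroxyeudesm-11-en-1β-yl]methyl}phenyl)propan-1-one (deformyl target) | C=C(C)[C@@H]1CC[C@@]2(C)[C@H](Cc3c(O)cc(O)c(C(=O)C(C)C)c3O)CC[C@@](C)(O)[C@@H]2C1
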